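## Retrosynthetic overview

1. Target 20 ⇒ fluoride cleavage of the two outer aryl silyl ethers of tetraester 19. The four identical esters are made two at a time from symmetrical anhydride 9: first on the two enol hydroxyls of quinone 16 (giving 17), then, after quinone-to-hydroquinone reduction (18), on the two new phenols.
2. 9 ⇒ carboxylate salt 7 plus its mixed anhydride 8; 7 ⇒ carboxylesterase hydrolysis of methyl ester 6 ⇒ Still–Gennari Z-olefination of (2R,3S)-2,3-epoxybutanal 4 ⇒ Sharpless asymmetric epoxidation of (E)-but-2-en-1-ol 1, which sets both stereocentres (ee raised by crystallising 4-nitrobenzoate 3).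
3. 16 ⇒ hydrogenolysis and air oxidation of tetrabenzyl ether 14 ⇒ double Suzuki–Miyaura coupling of dibromide 12 with boronic acid 13 ⇒ reduction and benzylation of bromanilic acid 10.
4. Ring order: the oxirane is the only ring built (step 1) and is carried unchanged into all four acyl groups. The three six-membered rings are bought; the central one is functionalised first, then joined to the two outer ones, and afterwards only changes oxidation level. No ring is formed afterwards.

Assumption: the acyl groups are read from the SMILES as (2Z,4S,5S)-4,5-epoxyhex-2-enoyl (trans-oxirane), and crotyl alcohol is bought as the E isomer (about 96% E or better).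

## Route

Step 1
Reactants: 1 (E)-but-2-en-1-ol
Product: 3 [(2S,3S)-3-methyloxiran-2-yl]methyl 4-nitrobenzoate, via (2S,3S)-2,3-epoxybutan-1-ol 2 (not isolated)
Conditions: Ti(OiPr)4 (5 mol%), L-(+)-diisopropyl tartrate (7 mol%), tBuOOH (2 equiv), 4 Å MS, CH2Cl2, −20 °C; P(OMe)3; then 4-O2NC6H4COCl, Et3N, 0 °C; recrystallise (Et2O/hexane)
Reagents that add atoms: tert-butyl hydroperoxide, CC(C)(C)OO; 4-nitrobenzoyl chloride, O=C(Cl)c1ccc(cc1)[N+](=O)[O-]
Why: Katsuki–Sharpless asymmetric epoxidation with the catalytic titanium/L-(+)-tartrate complex delivers oxygen to one face of the E-alkene and sets the trans (2S,3S) oxirane, and in-flask acylation gives a crystalline ester whose recrystallisation raises the ee to above 98% and removes the cis-epoxide arising from residual Z-alkene.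

Step 2
Reactants: 3 [(2S,3S)-3-methyloxiran-2-yl]methyl 4-nitrobenzoate
Product: 2 (2S,3S)-2,3-epoxybutan-1-ol
Conditions: K2CO3 (0.2 equiv), MeOH, 0 °C, 1 h; silica pad, cold concentration, bulb-to-bulb distillation
Reagents that add atoms: none
Why: Base-catalysed transesterification (methanolysis) of the activated nitrobenzoate is fast at 0 °C with catalytic carbonate, so Payne rearrangement and epoxide opening do not compete and both stereocentres are untouched.

Step 3
Reactants: 2 (2S,3S)-2,3-epoxybutan-1-ol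
Product: 4 (2R,3S)-2,3-epoxybutanal
Conditions: Dess–Martin periodinane (1.2 equiv), NaHCO3, CH2Cl2, 0 °C to rt; pentane, filtration through Celite/silica, cold concentration to a solution used the same day
Reagents that add atoms: none
Why: Dess–Martin oxidation is neutral and non-aqueous, so the water-soluble, volatile α-epoxy aldehyde forms without epimerisation or hydration (the C2 descriptor changes from S to R only because CHO now outranks the ring carbon).

Step 4
Reactants: 4 (2R,3S)-2,3-epoxybutanal; 5 methyl [bis(2,2,2-trifluoroethoxy)phosphoryl]acetate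
Product: 6 methyl (2Z,4S,5S)-4,5-epoxyhex-2-enoate
Conditions: 5, KN(SiMe3)2, 18-crown-6, THF, −78 °C; then 4, −78 °C; chromatography, cold evaporation
Reagents that add atoms: none
Why: In the Still–Gennari variant of the Horner–Wadsworth–Emmons reaction the electron-poor trifluoroethyl phosphonate eliminates fast from the kinetic adduct under dissociating conditions to give the Z-enoate (typically 10:1 or better), and −78 °C leaves the oxirane and its stereocentres untouched.

Step 5
Reactants: 6 methyl (2Z,4S,5S)-4,5-epoxyhex-2-enoate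
Product: 7 sodium (2Z,4S,5S)-4,5-epoxyhex-2-enoate
Conditions: pig liver esterase (a carboxylesterase), 0.05 M sodium phosphate buffer pH 7.5/acetone 9:1, pH-stat with 0.5 M NaOH, 25 °C; ultrafiltration, Et2O wash, lyophilisation
Reagents that add atoms: water, O (carboxylate oxygen); sodium hydroxide, [Na+].[OH-] (sodium ion)
Why: Enzymatic ester hydrolysis by a carboxylesterase works at pH 7.5 without Z/E isomerisation or conjugate addition and gives the carboxylate salt directly, so the Z-γ,δ-epoxy acid, which lactonises on acidification, is never set free.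

Step 6
Reactants: 7 sodium (2Z,4S,5S)-4,5-epoxyhex-2-enoate
Product: 8 (2Z,4S,5S)-4,5-epoxyhex-2-enoic 2,4,6-trichlorobenzoic anhydride
Conditions: 2,4,6-Cl3C6H2COCl (1 equiv), 15-crown-5 (5 mol%), THF, 0 °C, 1 h; NaCl filtered off under Ar; filtrate assayed by 1H NMR and used the same day
Reagents that add atoms: 2,4,6-trichlorobenzoyl chloride, O=C(Cl)c1c(Cl)cc(Cl)cc1Cl
Why: O-acylation of the carboxylate by the hindered aroyl chloride (mixed-anhydride formation, the first stage of the Yamaguchi protocol) needs neither an amine base nor the free acid, so the Z-alkene and both stereocentres are untouched, and running it to completion leaves no aroyl chloride that could later acylate the phenols.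

Step 7
Reactants: 8 (2Z,4S,5S)-4,5-epoxyhex-2-enoic 2,4,6-trichlorobenzoic anhydride; 7 sodium (2Z,4S,5S)-4,5-epoxyhex-2-enoate
Product: 9 (2Z,4S,5S)-4,5-epoxyhex-2-enoic anhydride
Conditions: 7 (1 equiv), 15-crown-5 (5 mol%), THF/toluene, 0 °C to rt, 2 h; sodium 2,4,6-trichlorobenzoate filtered off under Ar; cold concentration; stored at −20 °C under Ar
Reagents that add atoms: none
Why: In this nucleophilic acyl substitution the carboxylate attacks the unhindered enoyl carbonyl of the mixed anhydride and expels the better leaving group 2,4,6-trichlorobenzoate, whose sodium salt precipitates, so the acid is obtained as its neutral, storable symmetrical anhydride with no stereocentre involved.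

Step 8
Reactants: 10 2,5-dibromo-3,6-dihydroxy-1,4-benzoquinone (bromanilic acid)
Product: 11 3,6-dibromobenzene-1,2,4,5-tetrol
Conditions: SnCl2·2H2O, conc. HCl, 90 °C, then 0 °C (product crystallises), Ar
Reagents that add atoms: none
Why: Two-electron quinone-to-hydroquinone reduction by SnCl2 in acid is classical for anilic acids and leaves the aryl C–Br bonds intact.

Step 9
Reactants: 11 3,6-dibromobenzene-1,2,4,5-tetrol
Product: 12 1,4-dibromo-2,3,5,6-tetrakis(benzyloxy)benzene
Conditions: BnBr (6 equiv), K2CO3 (8 equiv), degassed DMF, 60 °C, Ar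
Reagents that add atoms: benzyl bromide, BrCc1ccccc1
Why: Exhaustive Williamson etherification of the four phenoxides under oxygen-free conditions locks the air-sensitive tetrol as hydrogenolysable benzyl ethers.

Step 10
Reactants: 12 1,4-dibromo-2,3,5,6-tetrakis(benzyloxy)benzene; 13 [4-(tert-butyldimethylsilyloxy)phenyl]boronic acid (3 equiv)
Product: 14 2',3',5',6'-tetrakis(benzyloxy)-4,4''-bis(tert-butyldimethylsilyloxy)-1,1':4',1''-terphenyl
Conditions: Pd(OAc)2 (5 mol%), SPhos (2-dicyclohexylphosphino-2',6'-dimethoxybiphenyl, 10 mol%), K3PO4·H2O (6 equiv), toluene, 90 °C, Ar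
Reagents that add atoms: none
Why: In this double Suzuki–Miyaura coupling the bulky electron-rich biarylphosphine lets palladium insert into the hindered di-ortho-alkoxy C–Br bonds, while the nearly anhydrous phosphate base spares the aryl silyl ethers.

Step 11
Reactants: 14 2',3',5',6'-tetrakis(benzyloxy)-4,4''-bis(tert-butyldimethylsilyloxy)-1,1':4',1''-terphenyl
Product: 16 2,5-bis[4-(tert-butyldimethylsilyloxy)phenyl]-3,6-dihydroxy-1,4-benzoquinone, via bis-silyl leucoatromentin 15 (not isolated)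
Conditions: H2 (1 atm), Pd(OH)2/C, THF/EtOAc, rt; Ar purge, Celite filtration; then air (O2) bubbled through the filtrate, rt, 2 h; crystallisation
Reagents that add atoms: none
Why: Catalytic hydrogenolysis cleaves the four benzyl ethers under neutral conditions that do not touch the silyl ethers, and the very electron-rich tetrol then autoxidises in air (hydroquinone-to-quinone oxidation) to the 2,5-dihydroxyquinone, which, unlike the tetrol, is bench-stable and can be purified and stored.

Step 12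
Reactants: 16 2,5-bis[4-(tert-butyldimethylsilyloxy)phenyl]-3,6-dihydroxy-1,4-benzoquinone; 9 (2Z,4S,5S)-4,5-epoxyhex-2-enoic anhydride
Product: 17 2,5-bis[4-(tert-butyldimethylsilyloxy)phenyl]-3,6-dioxocyclohexa-1,4-diene-1,4-diyl bis[(2Z,4S,5S)-4,5-epoxyhex-2-enoate]
Conditions: 9 (1.2 equiv), 4-(dimethylamino)pyridine (10 mol%), CH2Cl2, −10 °C; then N,N'-diisopropylcarbodiimide (1.2 equiv) added over 30 min, −10 to 0 °C, Ar, dark; urea filtered off, short silica plug, cold concentration
Reagents that add atoms: none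
Why: This Steglich-type acyl transfer esterifies the two acidic enol hydroxyls, as in the classical enol acetates of atromentin, and the carbodiimide turns the acid released by the first transfer back into acylating agent, so one molecule of 9 delivers both acyl groups and no carboxylate is left to reverse the acylation, while low temperature and little pyridine catalyst limit Z-to-E leakage and the stereocentres are not involved.

Step 13
Reactants: 17 2,5-bis[4-(tert-butyldimethylsilyloxy)phenyl]-3,6-dioxocyclohexa-1,4-diene-1,4-diyl bis[(2Z,4S,5S)-4,5-epoxyhex-2-enoate]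
Product: 18 4,4''-bis(tert-butyldimethylsilyloxy)-2',5'-dihydroxy-1,1':4',1''-terphenyl-3',6'-diyl bis[(2Z,4S,5S)-4,5-epoxyhex-2-enoate]
Conditions: Na2S2O4 (3 equiv), EtOAc/0.2 M sodium phosphate buffer pH 6.5, 0 °C, 10 min, Ar; phase separation, Na2SO4, cold concentration; used at once
Reagents that add atoms: none
Why: Two-electron quinone-to-hydroquinone reduction by dithionite is complete within minutes in the cold buffered two-phase system, too fast for the enol esters to hydrolyse or for the Z-enoates and oxiranes to react, and a 1,2-acyl shift in the product would be harmless because every ring oxygen ends up carrying the same acyl group.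

Step 14
Reactants: 18 4,4''-bis(tert-butyldimethylsilyloxy)-2',5'-dihydroxy-1,1':4',1''-terphenyl-3',6'-diyl bis[(2Z,4S,5S)-4,5-epoxyhex-2-enoate]; 9 (2Z,4S,5S)-4,5-epoxyhex-2-enoic anhydride
Product: 19 4,4''-bis(tert-butyldimethylsilyloxy)-1,1':4',1''-terphenyl-2',3',5',6'-tetrayl tetrakis[(2Z,4S,5S)-4,5-epoxyhex-2-enoate]
Conditions: 9 (1.3 equiv), N,N'-diisopropylcarbodiimide (1.3 equiv), 4-(dimethylamino)pyridine (20 mol%), CH2Cl2, −10 to 0 °C, Ar, dark; urea filtered off, chromatography
Reagents that add atoms: none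
Why: The same Steglich-type esterification acylates the two remaining hindered phenols, the anhydride and the carbodiimide together supplying both acyl groups from one molecule of 9 without the free acid ever accumulating, and the stereocentres are not involved.

Step 15
Reactants: 19 4,4''-bis(tert-butyldimethylsilyloxy)-1,1':4',1''-terphenyl-2',3',5',6'-tetrayl tetrakis[(2Z,4S,5S)-4,5-epoxyhex-2-enoate]
Product: 20 4,4''-dihydroxy-1,1':4',1''-terphenyl-2',3',5',6'-tetrayl tetrakis[(2Z,4S,5S)-4,5-epoxyhex-2-enoate] (CNP0249571.1)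
Conditions: Bu4NF/AcOH (1:1, 3 equiv), THF, 0 °C, 20 min; pH 7 buffer work-up
Reagents that add atoms: none
Why: Fluoride-mediated desilylation cleaves aryl silyl ethers within minutes at 0 °C, and the acetic acid buffer protonates the phenoxide at once, so the hindered aryl esters, Z-enoates and oxiranes are not attacked.

## Compound list

1 | (E)-but-2-en-1-ol | C/C=C/CO | starting material
2 | (2S,3S)-2,3-epoxybutan-1-ol | C[C@@H]1O[C@H]1CO | intermediate
3 | [(2S,3S)-3-methyloxiran-2-yl]methyl 4-nitrobenzoate | C[C@@H]1O[C@H]1COC(=O)c1ccc(cc1)[N+](=O)[O-] | intermediate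
4 | (2R,3S)-2,3-epoxybutanal | C[C@@H]1O[C@H]1C=O | intermediate
5 | methyl [bis(2,2,2-trifluoroethoxy)phosphoryl]acetate | COC(=O)CP(=O)(OCC(F)(F)F)OCC(F)(F)F | starting material
6 | methyl (2Z,4S,5S)-4,5-epoxyhex-2-enoate | C[C@@H]1O[C@H]1/C=C\C(=O)OC | intermediate
7 | sodium (2Z,4S,5S)-4,5-epoxyhex-2-enoate | C[C@@H]1O[C@H]1/C=C\C(=O)[O-].[Na+] | intermediate
8 | (2Z,4S,5S)-4,5-epoxyhex-2-enoic 2,4,6-trichlorobenzoic anhydride | C[C@@H]1O[C@H]1/C=C\C(=O)OC(=O)c1c(Cl)cc(Cl)cc1Cl | intermediate
9 | (2Z,4S,5S)-4,5-epoxyhex-2-enoic anhydride | C[C@@H]1O[C@H]1/C=C\C(=O)OC(=O)/C=C\[C@@H]1O[C@H]1C | intermediate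
10 | 2,5-dibromo-3,6-dihydroxy-1,4-benzoquinone (bromanilic acid) | O=C1C(Br)=C(O)C(=O)C(Br)=C1O | starting material
11 | 3,6-dibromobenzene-1,2,4,5-tetrol | Oc1c(O)c(Br)c(O)c(O)c1Br | intermediate
12 | 1,4-dibromo-2,3,5,6-tetrakis(benzyloxy)benzene | Brc1c(OCc2ccccc2)c(OCc2ccccc2)c(Br)c(OCc2ccccc2)c1OCc1ccccc1 | intermediate
13 | [4-(tert-butyldimethylsilyloxy)phenyl]boronic acid | CC(C)(C)[Si](C)(C)Oc1ccc(cc1)B(O)O | starting material
14 | 2',3',5',6'-tetrakis(benzyloxy)-4,4''-bis(tert-butyldimethylsilyloxy)-1,1':4',1''-terphenyl | CC(C)(C)[Si](C)(C)Oc1ccc(cc1)-c1c(OCc2ccccc2)c(OCc2ccccc2)c(-c2ccc(O[Si](C)(C)C(C)(C)C)cc2)c(OCc2ccccc2)c1OCc1ccccc1 | intermediate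
15 | 4,4''-bis(tert-butyldimethylsilyloxy)-1,1':4',1''-terphenyl-2',3',5',6'-tetrol (bis-silyl leucoatromentin) | CC(C)(C)[Si](C)(C)Oc1ccc(cc1)-c1c(O)c(O)c(-c2ccc(O[Si](C)(C)C(C)(C)C)cc2)c(O)c1O | intermediate
16 | 2,5-bis[4-(tert-butyldimethylsilyloxy)phenyl]-3,6-dihydroxy-1,4-benzoquinone | O=C1C(O)=C(c2ccc(O[Si](C)(C)C(C)(C)C)cc2)C(=O)C(O)=C1c1ccc(O[Si](C)(C)C(C)(C)C)cc1 | intermediate
17 | 2,5-bis[4-(tert-butyldimethylsilyloxy)phenyl]-3,6-dioxocyclohexa-1,4-diene-1,4-diyl bis[(2Z,4S,5S)-4,5-epoxyhex-2-enoate] | O=C1C(OC(=O)/C=C\[C@@H]2O[C@H]2C)=C(c2ccc(O[Si](C)(C)C(C)(C)C)cc2)C(=O)C(OC(=O)/C=C\[C@@H]2O[C@H]2C)=C1c1ccc(O[Si](C)(C)C(C)(C)C)cc1 | intermediate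
18 | 4,4''-bis(tert-butyldimethylsilyloxy)-2',5'-dihydroxy-1,1':4',1''-terphenyl-3',6'-diyl bis[(2Z,4S,5S)-4,5-epoxyhex-2-enoate] | Oc1c(OC(=O)/C=C\[C@@H]2O[C@H]2C)c(-c2ccc(O[Si](C)(C)C(C)(C)C)cc2)c(O)c(OC(=O)/C=C\[C@@H]2O[C@H]2C)c1-c1ccc(O[Si](C)(C)C(C)(C)C)cc1 | intermediate
19 | 4,4''-bis(tert-butyldimethylsilyloxy)-1,1':4',1''-terphenyl-2',3',5',6'-tetrayl tetrakis[(2Z,4S,5S)-4,5-epoxyhex-2-enoate] | C[C@@H]1O[C@H]1/C=C\C(=O)Oc1c(OC(=O)/C=C\[C@@H]2O[C@H]2C)c(-c2ccc(O[Si](C)(C)C(C)(C)C)cc2)c(OC(=O)/C=C\[C@@H]2O[C@H]2C)c(OC(=O)/C=C\[C@@H]2O[C@H]2C)c1-c1ccc(O[Si](C)(C)C(C)(C)C)cc1 | intermediate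
20 | 4,4''-dihydroxy-1,1':4',1''-terphenyl-2',3',5',6'-tetrayl tetrakis[(2Z,4S,5S)-4,5-epoxyhex-2-enoate] | C[C@@H]1O[C@H]1/C=C\C(=O)Oc1c(OC(=O)/C=C\[C@@H]2O[C@H]2C)c(-c2ccc(O)cc2)c(OC(=O)/C=C\[C@@H]2O[C@H]2C)c(OC(=O)/C=C\[C@@H]2O[C@H]2C)c1-c1ccc(O)cc1 | target

## Step count and weak points

Total step count: 15. Longest linear sequence: 11 steps (steps 1, 2, 3, 4, 5, 6, 7, 12, 13, 14, 15); the core branch (steps 8–11) joins at step 12, and anhydride 9 enters at steps 12 and 14.

Three steps most likely to fail: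

Step 4 (Z-olefination of the volatile epoxy aldehyde). The risks are loss or hydration of aldehyde 4 and an insufficient Z/E ratio. The fallback sets out from phosphonate 5 and comes back at 6, and puts the olefination before the epoxidation. Phosphonate 5 and (E)-but-2-enal (crotonaldehyde, achiral) under the same KN(SiMe3)2/18-crown-6 conditions give methyl (2Z,4E)-hexa-2,4-dienoate F1. Shi epoxidation of it uses the L-sorbose-derived ketone 1,2:4,5-di-O-isopropylidene-β-L-erythro-2,3-hexodiulo-2,6-pyranose (the enantiomer of the fructose-derived epoxidation ketone, 30 mol%) with KHSO5 (as 2KHSO5·KHSO4·K2SO4) and K2CO3 at pH 10.5 in MeCN/dimethoxymethane/H2O at 0 °C. The dioxirane attacks only the electron-richer 4,5-alkene, from the face that gives (4S,5S), and so yields 6 without any aldehyde handling. The ee (low to mid 90s) is then not upgraded by crystallisation, so 19 must be checked for diastereomers.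

Step 12 (esterification of the enol hydroxyls of the quinone). The risks are reversal of the acyl transfer to the acidic enol hydroxyls, hydrolysis of the enol esters of 17 on work-up, and Z-to-E leakage caused by the pyridine catalyst. The fallback sets out from aldehyde 4 and terphenyl 14 and comes back at 19, bypassing 16, 17 and 18. It esterifies all four hydroxyls at the tetrol stage and carries the chain as an alkyne, which can neither isomerise nor lactonise, so the four Z-alkenes are made last. Corey–Fuchs olefination of 4 (CBr4, PPh3, Et3N, CH2Cl2, −20 °C) gives (2S,3S)-2-(2,2-dibromoethenyl)-3-methyloxirane F2. Treatment with n-BuLi (2.1 equiv, THF, −78 °C) followed by ClCO2Me gives methyl (4S,5S)-4,5-epoxyhex-2-ynoate F3. LiOH (THF/H2O, 0 °C) and cold acidification to pH 3 give (4S,5S)-4,5-epoxyhex-2-ynoic acid F4. Terphenyl 14 is hydrogenolysed as in step 11 but kept under Ar, so that tetrol 15 is used without exposure to air. N,N'-diisopropylcarbodiimide (CH2Cl2, −20 °C, 5 mol% 4-(dimethylamino)pyridine) then joins four molecules of the acid to 15, giving 4,4''-bis(tert-butyldimethylsilyloxy)-1,1':4',1''-terphenyl-2',3',5',6'-tetrayl tetrakis[(4S,5S)-4,5-epoxyhex-2-ynoate] F5. Semihydrogenation over Pd/CaCO3 poisoned with Pb(OAc)2 (quinoline, H2 1 atm, EtOAc, 0 °C) adds hydrogen syn to each alkyne and delivers 19.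

Step 15 (final desilylation). The risks are ester cleavage or acyl transfer by fluoride or acetate, and oxirane opening. The fallback sets out from 14 and comes back at 20. It swaps the silyl groups for acetates at the robust stage and removes them at the end with a lipase. Bu4NF (THF, rt) on 14 gives 2',3',5',6'-tetrakis(benzyloxy)-1,1':4',1''-terphenyl-4,4''-diol F6, and Ac2O/pyridine turns it into 2',3',5',6'-tetrakis(benzyloxy)-1,1':4',1''-terphenyl-4,4''-diyl diacetate F7. Hydrogenolysis and air oxidation as in step 11 give 2,5-bis(4-acetoxyphenyl)-3,6-dihydroxy-1,4-benzoquinone F8. Esterification with anhydride 9 as in step 12 gives 2,5-bis(4-acetoxyphenyl)-3,6-dioxocyclohexa-1,4-diene-1,4-diyl bis[(2Z,4S,5S)-4,5-epoxyhex-2-enoate] F9. Dithionite reduction as in step 13 gives 4,4''-diacetoxy-2',5'-dihydroxy-1,1':4',1''-terphenyl-3',6'-diyl bis[(2Z,4S,5S)-4,5-epoxyhex-2-enoate] F10, and esterification as in step 14 gives 4,4''-diacetoxy-1,1':4',1''-terphenyl-2',3',5',6'-tetrayl tetrakis[(2Z,4S,5S)-4,5-epoxyhex-2-enoate] F11. Immobilised Candida antarctica lipase B (a lipase) with n-BuOH in tBuOMe at 30 °C then transfers only the two unhindered acetyl groups to butanol; the four crowded Z-enoates do not fit the acyl pocket, and 20 results.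

## Further compounds

F1 | step 4 | methyl (2Z,4E)-hexa-2,4-dienoate | C/C=C/C=C\C(=O)OC
F2 | step 12 | (2S,3S)-2-(2,2-dibromoethenyl)-3-methyloxirane | C[C@@H]1O[C@H]1C=C(Br)Br
F3 | step 12 | methyl (4S,5S)-4,5-epoxyhex-2-ynoate | C[C@@H]1O[C@H]1C#CC(=O)OC
F4 | step 12 | (4S,5S)-4,5-epoxyhex-2-ynoic acid | C[C@@H]1O[C@H]1C#CC(=O)O
F5 | step 12 | 4,4''-bis(tert-butyldimethylsilyloxy)-1,1':4',1''-terphenyl-2',3',5',6'-tetrayl tetrakis[(4S,5S)-4,5-epoxyhex-2-ynoate] | C[C@@H]1O[C@H]1C#CC(=O)Oc1c(OC(=O)C#C[C@@H]2O[C@H]2C)c(-c2ccc(O[Si](C)(C)C(C)(C)C)cc2)c(OC(=O)C#C[C@@H]2O[C@H]2C)c(OC(=O)C#C[C@@H]2O[C@H]2C)c1-c1ccc(O[Si](C)(C)C(C)(C)C)cc1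
F6 | step 15 | 2',3',5',6'-tetrakis(benzyloxy)-1,1':4',1''-terphenyl-4,4''-diol | Oc1ccc(cc1)-c1c(OCc2ccccc2)c(OCc2ccccc2)c(-c2ccc(O)cc2)c(OCc2ccccc2)c1OCc1ccccc1
F7 | step 15 | 2',3',5',6'-tetrakis(benzyloxy)-1,1':4',1''-terphenyl-4,4''-diyl diacetate | CC(=O)Oc1ccc(cc1)-c1c(OCc2ccccc2)c(OCc2ccccc2)c(-c2ccc(OC(C)=O)cc2)c(OCc2ccccc2)c1OCc1ccccc1
F8 | step 15 | 2,5-bis(4-acetoxyphenyl)-3,6-dihydroxy-1,4-benzoquinone | O=C1C(O)=C(c2ccc(OC(C)=O)cc2)C(=O)C(O)=C1c1ccc(OC(C)=O)cc1
F9 | step 15 | 2,5-bis(4-acetoxyphenyl)-3,6-dioxocyclohexa-1,4-diene-1,4-diyl bis[(2Z,4S,5S)-4,5-epoxyhex-2-enoate] | O=C1C(OC(=O)/C=C\[C@@H]2O[C@H]2C)=C(c2ccc(OC(C)=O)cc2)C(=O)C(OC(=O)/C=C\[C@@H]2O[C@H]2C)=C1c1ccc(OC(C)=O)cc1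
F10 | step 15 | 4,4''-diacetoxy-2',5'-dihydroxy-1,1':4',1''-terphenyl-3',6'-diyl bis[(2Z,4S,5S)-4,5-epoxyhex-2-enoate] | Oc1c(OC(=O)/C=C\[C@@H]2O[C@H]2C)c(-c2ccc(OC(C)=O)cc2)c(O)c(OC(=O)/C=C\[C@@H]2O[C@H]2C)c1-c1ccc(OC(C)=O)cc1
F11 | step 15 | 4,4''-diacetoxy-1,1':4',1''-terphenyl-2',3',5',6'-tetrayl tetrakis[(2Z,4S,5S)-4,5-epoxyhex-2-enoate] | C[C@@H]1O[C@H]1/C=C\C(=O)Oc1c(OC(=O)/C=C\[C@@H]2O[C@H]2C)c(-c2ccc(OC(C)=O)cc2)c(OC(=O)/C=C\[C@@H]2O[C@H]2C)c(OC(=O)/C=C\[C@@H]2O[C@H]2C)c1-c1ccc(OC(C)=O)cc1
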